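## Retrosynthetic overview

1. Target 12 ⇒ saturated keto lactone 11 by ketone dehydrogenation (C3a is quaternary, so only C6=C7 can form) ⇒ dioxolane 10.
2. Key disconnection C3a–C4, which closes the carbocycle (ring B) last: the lactone carbonyl C2 and the ketone C5 are 1,5-related through C3–C3a–C4, so C3a is the β-carbon of a butenolide and C4 the α-carbon of a ketone. In precursor 9 both carbons are electrophilic (butenolide β-carbon; bromomethyl carbon of a ketal-masked α-bromoketone) and are joined by a reductive 6-exo radical cyclisation. The single stereocentre C7a of the lactone (ring A), next to C3a, forces the cis ring fusion.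
3. 9 ⇒ 4-stannylbutenolide 7 + farnesyl bromide 8 (Stille); 7 ⇒ γ-hydroxy ynoate 5 (syn-stannylcupration, lactonisation: ring A); 5 ⇒ aldehyde 3 + methyl propiolate 4 (catalytic asymmetric alkynylation sets C7a); 3 ⇒ methyl 5-bromolevulinate 1.
4. Order of ring formation: temporary dioxolane (step 1), lactone ring A (step 4), carbocycle ring B (step 6).

Key step: step 6

Remark: atom numbers are those of the 1-benzofuran-2(3H)-one core of 12 (O1, C2, C3, C3a, C4 to C7, C7a) and are used for the corresponding atoms of all precursors; farnesyl = (2E,6E)-3,7,11-trimethyldodeca-2,6,10-trien-1-yl; the ligand antipode of step 3 is assumed to be fixed by a Mosher ester check on a test run so that the (R)-carbinol results.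

## Route

Step 1
Reactants: 1 methyl 5-bromo-4-oxopentanoate
Product: 2 methyl 3-[2-(bromomethyl)-1,3-dioxolan-2-yl]propanoate
Conditions: (Me3SiOCH2)2, Me3SiOTf (cat.), CH2Cl2, −78 to −20 °C
Reagents that add atoms: 1,2-bis(trimethylsilyloxy)ethane, C[Si](C)(C)OCCO[Si](C)(C)C
Why: Silyl triflate-catalysed dioxolane formation (Noyori ketalisation) masks the ketone before the hydride step and turns the bromomethyl carbon into a neopentyl-type radical precursor that resists substitution, while the ester is untouched under these aprotic conditions.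

Step 2
Reactants: 2 methyl 3-[2-(bromomethyl)-1,3-dioxolan-2-yl]propanoate
Product: 3 3-[2-(bromomethyl)-1,3-dioxolan-2-yl]propanal
Conditions: i-Bu2AlH (1.1 equiv), CH2Cl2, −78 °C; MeOH, aq. potassium sodium tartrate
Reagents that add atoms: none
Why: Partial ester reduction at −78 °C should stop at the aluminium hemiacetal, which releases the aldehyde only on work-up, and ketal and primary bromide are inert to the hydride at this temperature.

Step 3
Reactants: 3 3-[2-(bromomethyl)-1,3-dioxolan-2-yl]propanal; 4 methyl propiolate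
Product: 5 methyl (4R)-6-[2-(bromomethyl)-1,3-dioxolan-2-yl]-4-hydroxyhex-2-ynoate
Conditions: Me2Zn, ProPhenol ligand (20 mol%, antipode giving Si-face addition), Ph3PO (40 mol%), PhMe, 0 °C, slow addition of 3
Reagents that add atoms: none
Why: Catalytic asymmetric alkynylation of an aldehyde by an alkynylzinc bound to a dinuclear zinc–ProPhenol complex should deliver the propiolate to the Si face of 3 and so set the (R)-carbinol, the future C7a, as the only stereocentre that is introduced by a reagent.

Step 4
Reactants: 5 methyl (4R)-6-[2-(bromomethyl)-1,3-dioxolan-2-yl]-4-hydroxyhex-2-ynoate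
Product: 7 (5R)-5-{2-[2-(bromomethyl)-1,3-dioxolan-2-yl]ethyl}-4-(tributylstannyl)furan-2(5H)-one, via E-stannyl hydroxy enoate 6 (not isolated)
Conditions: Bu3SnH, LiN(i-Pr)2, THF, 0 °C; CuBr·SMe2, −78 °C; then 5, MeOH, −78 °C; PPTS (cat.), CH2Cl2, rt
Reagents that add atoms: tributyltin hydride, CCCC[SnH](CCCC)CCCC
Why: syn-Stannylcupration of the ynoate puts tin on the β-carbon and copper on the α-carbon, kinetic protonation by methanol at −78 °C should give the E enoate whose ester is cis to the carbinol, and lactonisation then closes ring A without touching the stereocentre; the neopentyl-type bromide should not be displaced at this temperature.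

Step 5
Reactants: 7 (5R)-5-{2-[2-(bromomethyl)-1,3-dioxolan-2-yl]ethyl}-4-(tributylstannyl)furan-2(5H)-one; 8 (2E,6E)-farnesyl bromide
Product: 9 (5R)-5-{2-[2-(bromomethyl)-1,3-dioxolan-2-yl]ethyl}-4-[(2E,6E)-3,7,11-trimethyldodeca-2,6,10-trien-1-yl]furan-2(5H)-one
Conditions: Pd2(dba)3 (2.5 mol%), AsPh3 (10 mol%), NMP, 45 °C
Reagents that add atoms: none
Why: Stille coupling of a vinylstannane with an allylic bromide should join the less hindered allyl terminus to C3a with retention of the E geometry, zerovalent palladium inserting into the allylic and not the neopentyl-type C–Br bond, under neutral conditions that leave the base-sensitive C7a–H alone.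

Step 6
Reactants: 9 (5R)-5-{2-[2-(bromomethyl)-1,3-dioxolan-2-yl]ethyl}-4-[(2E,6E)-3,7,11-trimethyldodeca-2,6,10-trien-1-yl]furan-2(5H)-one
Product: 10 (3aR,7aR)-5,5-(ethane-1,2-diyldioxy)-3a-[(2E,6E)-3,7,11-trimethyldodeca-2,6,10-trien-1-yl]hexahydro-1-benzofuran-2(3H)-one
Conditions: Bu3SnH (1.3 equiv, syringe pump over 8 h), AIBN (0.2 equiv), PhH (5 mM), 80 °C
Reagents that add atoms: none
Why: The tributyltin radical abstracts bromine from 9 to give a primary β,β-dialkoxyalkyl radical at C4, which adds to C3a, the β-carbon of the butenolide, and the lactone α-radical formed at C3 is then reduced by Bu3SnH. The closest known reaction type is the reductive Giese-type radical cyclisation of alkyl halides onto unsaturated lactones, which tolerates a fully substituted acceptor carbon because its transition state is early, and here it unites two carbons that are both electrophilic in 9. Ring B closes in the 6-exo-trig mode, the 7-endo attack at C3 being disfavoured by ring size and by polarity (nucleophilic radical, electrophilic β-carbon). The new quaternary stereocentre C3a is controlled by C7a, because the three-atom tether on C7a can reach the neighbouring sp2 carbon only on its own face of ring A, so the fusion should be cis, which is (3aR,7aR). The step needs cyclisation to outrun direct reduction and the 1,5-hydrogen shift from C7a to C4, and the low stationary Bu3SnH concentration, the gem-dialkoxy effect of the ketal at C5 and the polarity match are meant to secure this. Ketal, lactone and the three trisubstituted alkenes should stay untouched, since no 5- or 6-membered radical closure onto them is available.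

Step 7
Reactants: 10 (3aR,7aR)-5,5-(ethane-1,2-diyldioxy)-3a-[(2E,6E)-3,7,11-trimethyldodeca-2,6,10-trien-1-yl]hexahydro-1-benzofuran-2(3H)-one
Product: 11 (3aR,7aR)-3a-[(2E,6E)-3,7,11-trimethyldodeca-2,6,10-trien-1-yl]hexahydro-1-benzofuran-2,5-dione
Conditions: PPTS (0.3 equiv), acetone/H2O 9:1, 55 °C
Reagents that add atoms: water, O
Why: Mild acid-catalysed hydrolysis of the dioxolane, now an ordinary dialkyl ketal no longer deactivated by an α-bromine, should release the ketone with an acid too weak to protonate the trisubstituted alkenes or open the lactone.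

Step 8
Reactants: 11 (3aR,7aR)-3a-[(2E,6E)-3,7,11-trimethyldodeca-2,6,10-trien-1-yl]hexahydro-1-benzofuran-2,5-dione
Product: 12 (3aR,7aR)-3a-[(2E,6E)-3,7,11-trimethyldodeca-2,6,10-trien-1-yl]-3a,7a-dihydro-1-benzofuran-2,5(3H,4H)-dione
Conditions: IBX (2.5 equiv), 4-methoxypyridine N-oxide (2.5 equiv), DMSO, 25 to 45 °C
Reagents that add atoms: none
Why: IBX dehydrogenation of a ketone through its enol can only install the C6=C7 double bond because C4 is flanked by the quaternary C3a, the same centre blocks over-oxidation to a dienone or phenol, and neither stereocentre is touched.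

## Compound list

1 | methyl 5-bromo-4-oxopentanoate (methyl 5-bromolevulinate) | COC(=O)CCC(=O)CBr | starting material
2 | methyl 3-[2-(bromomethyl)-1,3-dioxolan-2-yl]propanoate | COC(=O)CCC1(CBr)OCCO1 | intermediate
3 | 3-[2-(bromomethyl)-1,3-dioxolan-2-yl]propanal | O=CCCC1(CBr)OCCO1 | intermediate
4 | methyl prop-2-ynoate (methyl propiolate) | COC(=O)C#C | starting material
5 | methyl (4R)-6-[2-(bromomethyl)-1,3-dioxolan-2-yl]-4-hydroxyhex-2-ynoate | COC(=O)C#C[C@H](O)CCC1(CBr)OCCO1 | intermediate
6 | methyl (2E,4R)-6-[2-(bromomethyl)-1,3-dioxolan-2-yl]-4-hydroxy-3-(tributylstannyl)hex-2-enoate | COC(=O)/C=C(/[Sn](CCCC)(CCCC)CCCC)[C@H](O)CCC1(CBr)OCCO1 | intermediate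
7 | (5R)-5-{2-[2-(bromomethyl)-1,3-dioxolan-2-yl]ethyl}-4-(tributylstannyl)furan-2(5H)-one | CCCC[Sn](CCCC)(CCCC)C1=CC(=O)O[C@@H]1CCC2(CBr)OCCO2 | intermediate
8 | (2E,6E)-farnesyl bromide ((2E,6E)-1-bromo-3,7,11-trimethyldodeca-2,6,10-triene) | CC(C)=CCC/C(C)=C/CC/C(C)=C/CBr | starting material
9 | (5R)-5-{2-[2-(bromomethyl)-1,3-dioxolan-2-yl]ethyl}-4-[(2E,6E)-3,7,11-trimethyldodeca-2,6,10-trien-1-yl]furan-2(5H)-one | CC(C)=CCC/C(C)=C/CC/C(C)=C/CC1=CC(=O)O[C@@H]1CCC2(CBr)OCCO2 | intermediate
10 | (3aR,7aR)-5,5-(ethane-1,2-diyldioxy)-3a-[(2E,6E)-3,7,11-trimethyldodeca-2,6,10-trien-1-yl]hexahydro-1-benzofuran-2(3H)-one | CC(C)=CCC/C(C)=C/CC/C(C)=C/C[C@]12CC3(OCCO3)CC[C@H]1OC(=O)C2 | intermediate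
11 | (3aR,7aR)-3a-[(2E,6E)-3,7,11-trimethyldodeca-2,6,10-trien-1-yl]hexahydro-1-benzofuran-2,5-dione | CC(C)=CCC/C(C)=C/CC/C(C)=C/C[C@]12CC(=O)CC[C@H]1OC(=O)C2 | intermediate
12 | (3aR,7aR)-3a-[(2E,6E)-3,7,11-trimethyldodeca-2,6,10-trien-1-yl]-3a,7a-dihydro-1-benzofuran-2,5(3H,4H)-dione | CC(C)=CCC/C(C)=C/CC/C(C)=C/C[C@]12CC(=O)C=C[C@H]1OC(=O)C2 | target

## Step count and risks

Total step count: 8. Longest linear sequence: 8 steps (1 to 12).

Steps most likely to fail:

Step 6. The open-chain radical may be reduced before it cyclises onto the fully substituted C3a, or it may take the allylic, oxygen-bearing hydrogen of C7a by a 1,5-shift, which would erase the stereocentre. The fallback closes the same C3a–C4 bond by an ionic Michael addition of a β-keto ester, whose mild carbonate enolisation should not touch the much less acidic C7a–H.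
- It sets out from methyl propiolate 4: commercial 4-[(tert-butyldimethylsilyl)oxy]butanal under the conditions of step 3 should give methyl (4R)-7-[(tert-butyldimethylsilyl)oxy]-4-hydroxyhept-2-ynoate F1.
- Stannylcupration and lactonisation as in step 4 should give (5R)-5-{3-[(tert-butyldimethylsilyl)oxy]propyl}-4-(tributylstannyl)furan-2(5H)-one F2.
- Stille coupling with 8 as in step 5 should give (5R)-5-{3-[(tert-butyldimethylsilyl)oxy]propyl}-4-farnesylfuran-2(5H)-one F3.
- HF·pyridine in THF should free (5R)-4-farnesyl-5-(3-hydroxypropyl)furan-2(5H)-one F4.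
- Dess–Martin periodinane should give 3-[(2R)-3-farnesyl-5-oxo-2,5-dihydrofuran-2-yl]propanal F5.
- Roskamp homologation with allyl diazoacetate and SnCl2 (cat.) in CH2Cl2 should give allyl 5-[(2R)-3-farnesyl-5-oxo-2,5-dihydrofuran-2-yl]-3-oxopentanoate F6.
- Cs2CO3 (0.2 equiv) in MeCN should close ring B by 6-exo Michael addition, cis for the same geometric reason as in step 6, to allyl (3aS,7aR)-3a-farnesyl-2,5-dioxooctahydro-1-benzofuran-4-carboxylate F7 (C4 epimers).
- Pd(PPh3)4 and morpholine in THF should remove the allyl group and the carboxyl carbon, and the route is rejoined at 11.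

Step 3. Facial discrimination may be insufficient for an unbranched aliphatic aldehyde, giving 5 of low enantiomeric purity. The fallback sets out from scalemic 5: oxidation with Dess–Martin periodinane should give methyl 6-[2-(bromomethyl)-1,3-dioxolan-2-yl]-4-oxohex-2-ynoate F8. Midland reduction of this ynone with (R)-Alpine-Borane, in which the alkyne acts as the small group, should return (4R)-5, and the route is rejoined at 5.

Step 8. Enol oxidation of the hindered ketone may be slow, so that oxidative attack on the triene side chain competes. The fallback sets out from 11: kinetic enolisation away from the neopentyl C4 with LiN(i-Pr)2 and Me3SiCl in THF at −78 °C should give (3aR,7aR)-3a-farnesyl-5-[(trimethylsilyl)oxy]-3a,4,7,7a-tetrahydro-1-benzofuran-2(3H)-one F9. Saegusa–Ito oxidation with Pd(OAc)2 in MeCN should then give 12 directly; any C4-regioisomeric silyl enol ether cannot eliminate and returns 11.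

## Further compounds

F1 | step 6 | methyl (4R)-7-[(tert-butyldimethylsilyl)oxy]-4-hydroxyhept-2-ynoate | COC(=O)C#C[C@H](O)CCCO[Si](C)(C)C(C)(C)C
F2 | step 6 | (5R)-5-{3-[(tert-butyldimethylsilyl)oxy]propyl}-4-(tributylstannyl)furan-2(5H)-one | CCCC[Sn](CCCC)(CCCC)C1=CC(=O)O[C@@H]1CCCO[Si](C)(C)C(C)(C)C
F3 | step 6 | (5R)-5-{3-[(tert-butyldimethylsilyl)oxy]propyl}-4-[(2E,6E)-3,7,11-trimethyldodeca-2,6,10-trien-1-yl]furan-2(5H)-one | CC(C)=CCC/C(C)=C/CC/C(C)=C/CC1=CC(=O)O[C@@H]1CCCO[Si](C)(C)C(C)(C)C
F4 | step 6 | (5R)-5-(3-hydroxypropyl)-4-[(2E,6E)-3,7,11-trimethyldodeca-2,6,10-trien-1-yl]furan-2(5H)-one | CC(C)=CCC/C(C)=C/CC/C(C)=C/CC1=CC(=O)O[C@@H]1CCCO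
F5 | step 6 | 3-{(2R)-5-oxo-3-[(2E,6E)-3,7,11-trimethyldodeca-2,6,10-trien-1-yl]-2,5-dihydrofuran-2-yl}propanal | CC(C)=CCC/C(C)=C/CC/C(C)=C/CC1=CC(=O)O[C@@H]1CCC=O
F6 | step 6 | allyl 3-oxo-5-{(2R)-5-oxo-3-[(2E,6E)-3,7,11-trimethyldodeca-2,6,10-trien-1-yl]-2,5-dihydrofuran-2-yl}pentanoate | CC(C)=CCC/C(C)=C/CC/C(C)=C/CC1=CC(=O)O[C@@H]1CCC(=O)CC(=O)OCC=C
F7 | step 6 | allyl (3aS,7aR)-2,5-dioxo-3a-[(2E,6E)-3,7,11-trimethyldodeca-2,6,10-trien-1-yl]octahydro-1-benzofuran-4-carboxylate | CC(C)=CCC/C(C)=C/CC/C(C)=C/C[C@]12C(C(=O)OCC=C)C(=O)CC[C@H]1OC(=O)C2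
F8 | step 3 | methyl 6-[2-(bromomethyl)-1,3-dioxolan-2-yl]-4-oxohex-2-ynoate | COC(=O)C#CC(=O)CCC1(CBr)OCCO1
F9 | step 8 | (3aR,7aR)-3a-[(2E,6E)-3,7,11-trimethyldodeca-2,6,10-trien-1-yl]-5-[(trimethylsilyl)oxy]-3a,4,7,7a-tetrahydro-1-benzofuran-2(3H)-one | CC(C)=CCC/C(C)=C/CC/C(C)=C/C[C@]12CC(O[Si](C)(C)C)=CC[C@H]1OC(=O)C2
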